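## Analysis of the target

Compound 44 is an elemane-type sesquiterpenoid hydroxy acid built on one cyclohexane ring, C5–C6–C7–C8–C9–C10 (elemane locants are used throughout). C10 is quaternary (methyl C14, vinyl C1=C2) and C9 is a CH2. O8 carries a (2Z)-4-acetoxy-2-methylbut-2-enoyl group, C7 the acrylic acid C11(=C13)–C12O2H, C6 a free hydroxyl, and C5 the unit C4(=C3)–C15H2OH. The five stereocentres are 5R,6S,7S,8R,10R: C5–C4, C6–O, C7–C11, C8–O and the C10 vinyl group lie on one ring face, and only the C10 methyl group lies on the other. The Z enoate with its allylic acetate can isomerise to E, and the free acid sits cis to both O6 and O8, so acid or base can close a 6,12-lactone or move the acyl group from O8 to O6. The unit C2=C1–C10–C5–C4=C3 is a cis-1,2-dialkenyl 1,5-diene that can undergo Cope rearrangement on heating. The hard points are four contiguous all-cis centres beside a quaternary carbon whose two substituents (methyl, vinyl) are nearly the same size, and four oxygen functions in four different states. The strategy rests on one feature: C10 bears a vinyl group, and its ring neighbour C9 can be the inner carbon of a second vinyl group before the C8–C9 bond exists. C10 can therefore be carried as a non-stereogenic methyl divinyl carbon, and a metathesis that forms C8=C9 closes the ring, makes C10 stereogenic and leaves the alkene through which O8 is delivered from C12.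

## Retrosynthetic reasoning

44 is traced to 43 by removal of three fluoride-labile groups, and 43 to alcohol 36 and acid 41 by cutting the O8–acyl bond. The Z enoate is the most fragile part, so it is attached last. Its geometry is taken from the ring of butenolide 37 (via 40).

36 is traced to methylene lactone 34 by closing the 12,8-lactone, to 31 by removing C13, and to iodolactone 30 and acid 29 by cutting the C8–O bond. Delivering O8 from the C12 carboxyl onto C8=C9 can only give a cis-fused γ-lactone, so C8 is set from C7 with no external reagent control. The forward sequence must remove iodine from C9, add C13 and reopen the lactone without letting it close again.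

29 is traced through 28 and 27 to diol 25, and 25 to methylene lactone 24 and lactone 21. The C4=C3 bond and the C15 alcohol both come from a γ-lactone whose carbonyl is C15 and whose α-CH2 is C4. This lactone also ties O6 up during the key step and keeps C4 saturated, so no second diene pair exists.

21 is traced to triene 20 by cutting C8=C9. This is the only ring bond whose formation can turn two identical vinyl groups on C10 into one ring carbon and one spectator vinyl group. The forward reaction must select the vinyl group that leaves the other cis to C5–C4.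

20 is traced to hydroxy ester 19 (acyl–oxygen bond, no stereochemical change), and 19 to aldehyde 12 and allyl chloride 16 (through 17 and 18) by cutting C6–C7. This one bond sets C6 and C7 together, and the vinyl group it leaves on C7 is the metathesis partner. The required face of 12 is the anti-Felkin one, so the allyl reagent has to carry the control.

12 is traced through thioester 11 to imide 10, and 10 to imide 8 and bromoacetate 9 by cutting C4–C5. C5 is the only stereocentre that must be made next to the prochiral C10, and the auxiliary sets it without reference to C10.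

8 is traced to acid 5 and auxiliary 6, 5 to ester 4, and 4 to dienol 2 and orthoacetate 3 by cutting C5–C10. A [3,3] shift of the dienol gives the methyl divinyl carbon in one step with no stereochemical question. 2 comes from enynol 1. The side fragment 16 is traced to 14 and 15 (alkene exchange) and 14 to 13.

## Alternatives that were turned down

Alternative 1: The ring bonds C5–C10 and C6–C7 are cut together. Forward, guaiacol A1 is oxidised (PhI(OAc)2, methanol) to its masked o-benzoquinone, whose diene C10=C1–C11=C7 is trapped by enol ether A2 to give bicyclo[2.2.2]octenone A3. Cleaving the C1=C11 bridge then frees the cyclohexane.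
- For: one step builds the ring, two ring bonds and the centres C5, C6, C7 and C10. Endo addition puts C5–C4 and C6–O on the face of the C1=C11 bridge, which is the all-cis array of 44. C10 is fixed by constitution (the methyl comes from the arene, C1 is a bridge carbon), so the methyl/vinyl discrimination of the chosen route does not arise. On this point Alternative 1 is stronger.
- Against: A3 is racemic, so a resolution or an auxiliary is needed. After bridge scission, C1 (aldehyde) and C11 (α-keto ester beside the epimerisable C7) each need a methylenation. The C9 ketal must be removed reductively, the C8 ketone reduced to the cis alcohol, and the lactol ether oxidised and methylenated.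
- Comparison: the chosen route is longer before the ring is closed, but it sets the absolute configuration with an auxiliary and a chiral reagent and brings in the vinyl groups as such.

Alternative 2: C5–C4 is cut. Forward, zerovalent palladium with a chiral bisphosphine (Pd(OAc)2, BINAP) inserts into the vinyl bromide of ester A4 and adds across one of the two enantiotopic enol ether alkenes. β-Hydride loss then gives the methylene δ-lactone A5.
- For: one catalytic step sets C10 and C5 from a Birch-derived arene. The lactone tether forces C10–C1 cis to C5–C4, which is the relationship the chosen route leaves to a modest conformational bias; here Alternative 2 is stronger. C3=C4 and O15 are present from the start.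
- Against: the carbopalladation creates a tertiary centre beside a quaternary one on an electron-rich trisubstituted alkene, and its enantioselectivity is uncertain. C6, C7 and C8 must then be built all-cis on a 1,3-dioxygenated ring with C7 between two carbonyl groups and configurationally labile. The lactone carbonyl C1 still has to be reduced and methylenated to the vinyl group.
- Comparison: the chosen route sets C5, C6 and C7 by acyclic methods before ring closure and derives C8 from C7 by lactonisation.

Alternative 3: C9–C10 and C5–C6 are cut. Forward, bis(silyloxy)diene A6 adds to the C10=C5 bond of the chiral butenolide A7 to give the endo adduct A8.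
- For: convergent, with absolute control from the menthyloxy acetal. C10–C1 is cis to C5–C4 by construction (again stronger on this point), O6 and the C8 carbonyl come from the diene, and C9 is already CH2.
- Against: the dienophile is a β-methyl butenolide that must form a quaternary carbon with an acid-sensitive, 2-substituted diene, which is a slow and doubtful cycloaddition. C4 arrives as a carboxyl carbon and needs C3 and C15 added. C1 is an acetal to be converted into the vinyl group. C7 is sp2 in A8 and must be set by protonation beside the C8 ketone before that ketone is reduced.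
- Comparison: the chosen route gets C3, C4 and C15 from a plain lactone by methylenation and reduction and leaves only one stereochemical risk, at C10.

Key step: step 12

Remarks.
- O12 is carried as a 4-methoxybenzyl ether in 20 and 21 so that it can be removed next to silyl ethers.
- (S,S)-TADDOL is (4S,5S)-2,2-dimethyl-α,α,α′,α′-tetraphenyl-1,3-dioxolane-4,5-dimethanol. Its cyclopentadienyltitanium allyl reagents are taken to attack the Re face of aldehydes, the sense needed at C6.
- Compounds 26–43 are named as elemane derivatives with the locants of 44. Their ring stereocentres have the arrangement of 44, and the SMILES in the list are authoritative.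
- After step 13 no step is run above room temperature, because of the 1,5-diene.

## Steps

Step 1
Reactants: 1 3-methylpent-2-en-4-yn-1-ol (E/Z mixture)
Product: 2 3-methylpenta-2,4-dien-1-ol (E/Z mixture)
Conditions: H2 (1 atm), Pd/CaCO3 poisoned with Pb(OAc)2 (Lindlar catalyst), quinoline, EtOAc, rt
Reagents that add atoms: none
Why: Lindlar semi-hydrogenation stops the terminal alkyne at the alkene; the E/Z ratio is irrelevant because this carbon becomes the non-stereogenic C10 in step 2.

Step 2
Reactants: 2 3-methylpenta-2,4-dien-1-ol; 3 triethyl orthoacetate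
Product: 4 ethyl 3-ethenyl-3-methylpent-4-enoate
Conditions: EtCO2H (cat.), 140 °C, EtOH distilled off
Reagents that add atoms: none
Why: Johnson–Claisen rearrangement: the mixed ketene acetal of the primary allylic alcohol undergoes the [3,3] shift, forming C5–C10 and a quaternary C10 with two identical vinyl groups, so no stereocontrol is needed.

Step 3
Reactants: 4 ethyl 3-ethenyl-3-methylpent-4-enoate
Product: 5 3-ethenyl-3-methylpent-4-enoic acid
Conditions: LiOH, THF/MeOH/H2O, rt; then aq. HCl
Reagents that add atoms: lithium hydroxide, [Li+].[OH-]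
Why: Ester saponification; the skipped diene is inert to hydroxide.

Step 4
Reactants: 5 3-ethenyl-3-methylpent-4-enoic acid; 6 (4S)-4-benzyl-1,3-oxazolidin-2-one
Product: 8 (4S)-4-benzyl-3-(3-ethenyl-3-methylpent-4-enoyl)-1,3-oxazolidin-2-one, via mixed pivalic anhydride 7 (not isolated)
Conditions: tBuCOCl, Et3N, THF, −20 °C; then 6, LiCl, rt
Reagents that add atoms: pivaloyl chloride, CC(C)(C)C(Cl)=O (in 7 only)
Why: N-acylation of the oxazolidinone through the mixed anhydride; the CH2C=O carbonyl of 7 is less hindered than the pivaloyl one and reacts first.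

Step 5
Reactants: 8 (4S)-4-benzyl-3-(3-ethenyl-3-methylpent-4-enoyl)-1,3-oxazolidin-2-one; 9 tert-butyl bromoacetate
Product: 10 tert-butyl (3S)-3-{[(4S)-4-benzyl-2-oxo-1,3-oxazolidin-3-yl]carbonyl}-4-ethenyl-4-methylhex-5-enoate
Conditions: NaN(SiMe3)2, THF, −78 °C; then 9, −78 → −40 °C
Reagents that add atoms: none
Why: Evans alkylation: the chelated Z sodium enolate is alkylated on the face away from the benzyl group, which sets C5 (S). The tert-alkyl group on the enolate carbon slows the reaction, but the bromoacetate is unhindered and reactive enough.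

Step 6
Reactants: 10 tert-butyl (3S)-3-{[(4S)-4-benzyl-2-oxo-1,3-oxazolidin-3-yl]carbonyl}-4-ethenyl-4-methylhex-5-enoate
Product: 11 tert-butyl (3S)-4-ethenyl-3-[(ethylsulfanyl)carbonyl]-4-methylhex-5-enoate
Conditions: EtSH, nBuLi, THF, 0 °C; then 10, 0 °C → rt
Reagents that add atoms: ethanethiol, CCS
Why: Thiolate cleaves hindered N-acyl oxazolidinones at the exocyclic carbonyl and is too weak a base to epimerise C5. The thioester route avoids a γ-hydroxy ester, which would lactonise onto the tert-butyl ester.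

Step 7
Reactants: 11 tert-butyl (3S)-4-ethenyl-3-[(ethylsulfanyl)carbonyl]-4-methylhex-5-enoate
Product: 12 tert-butyl (3S)-4-ethenyl-3-formyl-4-methylhex-5-enoate
Conditions: iBu2AlH (1.2 equiv), CH2Cl2, −78 °C
Reagents that add atoms: none
Why: Thioesters are reduced at −78 °C to the aldehyde through a stable tetrahedral aluminate, faster than the tert-butyl ester reacts; the aldehyde is used at once to protect C5.

Step 8
Reactants: 13 but-3-en-1-ol
Product: 14 1-[(but-3-en-1-yloxy)methyl]-4-methoxybenzene
Conditions: NaH, 4-MeOC6H4CH2Cl, Bu4NI (cat.), THF/DMF, 0 °C → rt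
Reagents that add atoms: 4-methoxybenzyl chloride, COc1ccc(CCl)cc1
Why: Williamson etherification; the 4-methoxybenzyl ether can later be removed oxidatively beside silyl ethers.

Step 9
Reactants: 14 1-[(but-3-en-1-yloxy)methyl]-4-methoxybenzene; 15 (2Z)-1,4-dichlorobut-2-ene
Product: 16 1-{[(5-chloropent-3-en-1-yl)oxy]methyl}-4-methoxybenzene (mainly E)
Conditions: second-generation Grubbs catalyst RuCl2(=CHPh)(H2IMes)(PCy3) (2 mol%), 15 (3 equiv), CH2Cl2, 40 °C
Reagents that add atoms: none
Why: Cross-metathesis of a terminal alkene with excess 1,4-dichlorobut-2-ene gives the allylic chloride; its E/Z ratio does not matter because the titanium reagent of step 10 equilibrates.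

Step 10
Reactants: 16 1-{[(5-chloropent-3-en-1-yl)oxy]methyl}-4-methoxybenzene; 12 tert-butyl (3S)-4-ethenyl-3-formyl-4-methylhex-5-enoate
Product: 19 tert-butyl (3S)-4-ethenyl-3-[(1R,2R)-1-hydroxy-2-{2-[(4-methoxyphenyl)methoxy]ethyl}but-3-en-1-yl]-4-methylhex-5-enoate, via allylmagnesium chloride 17 (not isolated), via allyltitanium complex 18 (not isolated)
Conditions: Mg, THF, 0 °C; then TiCl(C5H5)[(S,S)-TADDOLate], Et2O, −78 → 0 °C; then 12, −78 °C; aq. NH4F
Reagents that add atoms: magnesium, [Mg] (in 17 only); TiCl(C5H5)[(S,S)-TADDOLate], CC1(C)O[C@H]2[C@H](O1)C(c3ccccc3)(c3ccccc3)O[Ti](Cl)(C3C=CC=C3)OC2(c3ccccc3)c3ccccc3 (in 18 only)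
Why: Hafner–Duthaler allyltitanation: the γ-substituted allyltitanium equilibrates to the E primary isomer and adds through a chair transition state, giving the anti C6/C7 adduct; the (S,S) ligand directs it to the Re face of the aldehyde (6R,7R). This is the anti-Felkin face with respect to C5, so the step relies on the strong reagent control of this reagent class.

Step 11
Reactants: 19 tert-butyl (3S)-4-ethenyl-3-[(1R,2R)-1-hydroxy-2-{2-[(4-methoxyphenyl)methoxy]ethyl}but-3-en-1-yl]-4-methylhex-5-enoate
Product: 20 (4S,5R)-5-{(3R)-5-[(4-methoxyphenyl)methoxy]pent-1-en-3-yl}-4-(3-methylpenta-1,4-dien-3-yl)dihydrofuran-2(3H)-one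
Conditions: camphor-10-sulfonic acid (0.2 equiv), PhMe, 70 °C
Reagents that add atoms: none
Why: Acid-catalysed lactonisation of a γ-hydroxy tert-butyl ester with loss of tert-butanol; the exchange is at the acyl carbon, so C6 is untouched and the cis lactone follows from steps 5 and 10.

Step 12
Reactants: 20 (4S,5R)-5-{(3R)-5-[(4-methoxyphenyl)methoxy]pent-1-en-3-yl}-4-(3-methylpenta-1,4-dien-3-yl)dihydrofuran-2(3H)-one
Product: 21 (3aS,4S,7R,7aR)-4-ethenyl-7-{2-[(4-methoxyphenyl)methoxy]ethyl}-4-methyl-3a,4,7,7a-tetrahydro-1-benzofuran-2(3H)-one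
Conditions: second-generation Grubbs catalyst RuCl2(=CHPh)(H2IMes)(PCy3) (5 mol%), CH2Cl2 (0.005 M), 40 °C
Reagents that add atoms: none
Why: The ruthenium benzylidene exchanges first with the C8 vinyl group, the only alkene not attached to a quaternary carbon; the new alkylidene adds across one C10 vinyl group to a ruthenacyclobutane, whose cycloreversion gives C8=C9 and a ruthenium methylidene that carries the chain with loss of ethene. The closest known reaction type is the diastereotopic-group-selective ring-closing metathesis of trienes with two identical alkenes on a prochiral carbon next to a stereocentre. One ring is closed, the cyclohexene, through a six-membered half-chair of C5–C10; no other ring can form because the two C10 vinyl groups share one carbon and C4 is a saturated lactone CH2. The one new stereocentre, C10, is under substrate control: the cis-fused lactone allows only the half-chair with C6–O axial and with C5–C4 and the C7 side chain equatorial (the flipped form would set C4 and C11 syn-diaxial), so the two spectator sites on C10 differ, one pseudo-axial and syn to the C6–O bond, the other pseudo-equatorial beside the ruthenacycle at C9. The step needs the spectator vinyl group in the pseudo-axial site (cis to C5–C4) and the methyl group in the pseudo-equatorial one; the planar vinyl group has the smaller axial demand and can turn its edge to the syn-axial oxygen, so this arrangement should be favoured, but the two groups are close in size and the preference is expected to be moderate. High dilution suppresses cross-metathesis, and the remaining C10 vinyl group is too hindered to react further.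

Step 13
Reactants: 21 (3aS,4S,7R,7aR)-4-ethenyl-7-{2-[(4-methoxyphenyl)methoxy]ethyl}-4-methyl-3a,4,7,7a-tetrahydro-1-benzofuran-2(3H)-one
Product: 24 (3aR,4S,7R,7aR)-4-ethenyl-7-{2-[(4-methoxyphenyl)methoxy]ethyl}-4-methyl-3-methylidene-3a,4,7,7a-tetrahydro-1-benzofuran-2(3H)-one, via Mannich base 22 (not isolated), via trimethylammonium iodide 23 (not isolated)
Conditions: LiN(SiMe3)2, THF, −78 °C; CH2=NMe2+ I−, −78 °C → rt; MeI, MeOH, rt; aq. NaHCO3, CH2Cl2
Reagents that add atoms: Eschenmoser's salt, C=[N+](C)C.[I-]; iodomethane, CI (in 23 only)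
Why: α-Methylenation of a lactone by Mannich reaction of its lithium enolate, quaternisation and E1cB loss of trimethylamine; C4 is the only enolisable position and the new C4=C3 carbon is not stereogenic.

Step 14
Reactants: 24 (3aR,4S,7R,7aR)-4-ethenyl-7-{2-[(4-methoxyphenyl)methoxy]ethyl}-4-methyl-3-methylidene-3a,4,7,7a-tetrahydro-1-benzofuran-2(3H)-one
Product: 25 (1R,2R,5S,6R)-5-ethenyl-6-(3-hydroxyprop-1-en-2-yl)-2-{2-[(4-methoxyphenyl)methoxy]ethyl}-5-methylcyclohex-3-en-1-ol
Conditions: iBu2AlH (4 equiv), CH2Cl2, −78 → 0 °C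
Reagents that add atoms: none
Why: 1,2-Reduction of the α-methylene lactone through the lactol gives the 2-methylidene-1,4-diol (O6–H and O15–H) and leaves the isolated alkenes alone.

Step 15
Reactants: 25 (1R,2R,5S,6R)-5-ethenyl-6-(3-hydroxyprop-1-en-2-yl)-2-{2-[(4-methoxyphenyl)methoxy]ethyl}-5-methylcyclohex-3-en-1-ol
Product: 27 15-[(tert-butyldimethylsilyl)oxy]-12-[(4-methoxybenzyl)oxy]-6-[(triethylsilyl)oxy]-13-norelema-1,3,8-triene, via mono-TBS ether 26 (not isolated)
Conditions: tBuMe2SiCl, imidazole, CH2Cl2, 0 °C; then Et3SiOTf, 2,6-lutidine, −78 → 0 °C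
Reagents that add atoms: tert-butyldimethylsilyl chloride, CC(C)(C)[Si](C)(C)Cl; triethylsilyl triflate, CC[Si](CC)(CC)OS(=O)(=O)C(F)(F)F
Why: The primary allylic O15–H is silylated selectively by the chloride and the hindered secondary O6–H then by the triflate; both ethers last to the final step and come off together.

Step 16
Reactants: 27 15-[(tert-butyldimethylsilyl)oxy]-12-[(4-methoxybenzyl)oxy]-6-[(triethylsilyl)oxy]-13-norelema-1,3,8-triene
Product: 28 15-[(tert-butyldimethylsilyl)oxy]-6-[(triethylsilyl)oxy]-13-norelema-1,3,8-trien-12-ol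
Conditions: DDQ, CH2Cl2/pH 7 buffer, 0 °C
Reagents that add atoms: none
Why: Oxidative cleavage of the 4-methoxybenzyl ether (hydride abstraction, hydrolysis of the hemiacetal) leaves silyl ethers and unactivated alkenes untouched.

Step 17
Reactants: 28 15-[(tert-butyldimethylsilyl)oxy]-6-[(triethylsilyl)oxy]-13-norelema-1,3,8-trien-12-ol
Product: 29 15-[(tert-butyldimethylsilyl)oxy]-6-[(triethylsilyl)oxy]-13-norelema-1,3,8-trien-12-oic acid
Conditions: TEMPO (0.2 equiv), PhI(OAc)2 (2.5 equiv), MeCN/pH 7 buffer, rt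
Reagents that add atoms: water, O
Why: Oxoammonium oxidation takes the primary alcohol through the aldehyde hydrate to the acid without attacking alkenes; O6 is silylated, so no 6,12-lactol can form.

Step 18
Reactants: 29 15-[(tert-butyldimethylsilyl)oxy]-6-[(triethylsilyl)oxy]-13-norelema-1,3,8-trien-12-oic acid
Product: 30 15-[(tert-butyldimethylsilyl)oxy]-9-iodo-6-[(triethylsilyl)oxy]-13-norelema-1,3-dien-12,8-olide (O8 cis to C7–C11; iodine trans to O8)
Conditions: I2, NaHCO3, MeCN, 0 °C, dark
Reagents that add atoms: iodine, II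
Why: Kinetic iodolactonisation of a cyclohex-2-enylacetic acid: the carboxylate opens the iodonium ion of C8=C9 at C8, which can only give the cis-fused γ-lactone, so O8 is cis to C7–C11 (8S) and iodine on C9 is trans to it. The other alkenes have no internal nucleophile within reach, and their iodonium ions revert.

Step 19
Reactants: 30 15-[(tert-butyldimethylsilyl)oxy]-9-iodo-6-[(triethylsilyl)oxy]-13-norelema-1,3-dien-12,8-olide
Product: 31 15-[(tert-butyldimethylsilyl)oxy]-6-[(triethylsilyl)oxy]-13-norelema-1,3-dien-12,8-olide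
Conditions: Bu3SnH, PhSeSePh (10 mol%), Et3B, air, PhMe, −78 °C
Reagents that add atoms: none
Why: Radical chain deiodination; the C9 radical is a 2,2-disubstituted but-3-enyl radical that could take the vinyl group from C10 by a 1,2-shift, so it is trapped at low temperature by PhSeH formed in situ, a much faster hydrogen donor than the stannane. C9 becomes CH2 and C8 is untouched.

Step 20
Reactants: 31 15-[(tert-butyldimethylsilyl)oxy]-6-[(triethylsilyl)oxy]-13-norelema-1,3-dien-12,8-olide
Product: 34 15-[(tert-butyldimethylsilyl)oxy]-6-[(triethylsilyl)oxy]elema-1,3,11(13)-trien-12,8-olide, via Mannich base 32 (not isolated), via trimethylammonium iodide 33 (not isolated)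
Conditions: LiN(SiMe3)2, THF, −78 °C; CH2=NMe2+ I−, −78 °C → rt; MeI, MeOH, rt; aq. NaHCO3, CH2Cl2
Reagents that add atoms: Eschenmoser's salt, C=[N+](C)C.[I-]; iodomethane, CI (in 33 only)
Why: The same α-methylenation as in step 13, now at C11 of the 12,8-lactone; it installs C13.

Step 21
Reactants: 34 15-[(tert-butyldimethylsilyl)oxy]-6-[(triethylsilyl)oxy]elema-1,3,11(13)-trien-12,8-olide
Product: 36 [2-(trimethylsilyl)ethoxy]methyl 15-[(tert-butyldimethylsilyl)oxy]-8-hydroxy-6-[(triethylsilyl)oxy]elema-1,3,11(13)-trien-12-oate, via lithium carboxylate 35 (not isolated)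
Conditions: LiOH (1.1 equiv), THF/H2O, 0 °C → rt; evaporate; Me3SiCH2CH2OCH2Cl (1.05 equiv), DMF, 0 °C
Reagents that add atoms: lithium hydroxide, [Li+].[OH-]; 2-(trimethylsilyl)ethoxymethyl chloride, C[Si](C)(C)CCOCCl
Why: Hydroxide opens the lactone at the acyl carbon and the carboxylate is alkylated on oxygen, so the acyl group is never activated and O8–H cannot close back; without an amine base the neutral hydroxyl does not react with the chloride.

Step 22
Reactants: 37 3-methylfuran-2(5H)-one
Product: 40 4-methoxybenzyl (2Z)-4-(acetyloxy)-2-methylbut-2-enoate, via potassium carboxylate 38 (not isolated), via hydroxy ester 39 (not isolated)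
Conditions: KOH (1.0 equiv), MeOH/H2O, rt; evaporate; 4-MeOC6H4CH2Cl, Bu4NI (cat.), DMF, rt; then Ac2O, pyridine, DMAP, 0 °C
Reagents that add atoms: potassium hydroxide, [K+].[OH-]; 4-methoxybenzyl chloride, COc1ccc(CCl)cc1; acetic anhydride, CC(=O)OC(C)=O
Why: Saponification of the butenolide gives the Z hydroxy carboxylate with the geometry of the ring; O-alkylation of the carboxylate and acetylation in the same pot keep it from closing back to the lactone.

Step 23
Reactants: 40 4-methoxybenzyl (2Z)-4-(acetyloxy)-2-methylbut-2-enoate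
Product: 41 (2Z)-4-(acetyloxy)-2-methylbut-2-enoic acid
Conditions: CF3CO2H, anisole, CH2Cl2, 0 °C
Reagents that add atoms: none
Why: Acidolysis of the 4-methoxybenzyl ester with anisole as cation trap; the acetate is stable, and the Z acid cannot lactonise because its hydroxyl is acylated.

Step 24
Reactants: 41 (2Z)-4-(acetyloxy)-2-methylbut-2-enoic acid; 36 [2-(trimethylsilyl)ethoxy]methyl 15-[(tert-butyldimethylsilyl)oxy]-8-hydroxy-6-[(triethylsilyl)oxy]elema-1,3,11(13)-trien-12-oate
Product: 43 [2-(trimethylsilyl)ethoxy]methyl 8-{[(2Z)-4-acetoxy-2-methylbut-2-enoyl]oxy}-15-[(tert-butyldimethylsilyl)oxy]-6-[(triethylsilyl)oxy]elema-1,3,11(13)-trien-12-oate, via mixed anhydride 42 (not isolated)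
Conditions: 2,4,6-Cl3C6H2COCl, Et3N, PhMe, rt; then 36, DMAP, PhMe, 0 °C → rt
Reagents that add atoms: 2,4,6-trichlorobenzoyl chloride, O=C(Cl)c1c(Cl)cc(Cl)cc1Cl (in 42 only)
Why: Yamaguchi esterification: DMAP is acylated at the less hindered enoyl carbonyl of the mixed anhydride and passes the acyl group to O8; low temperature and a short reaction time are used to keep the Z geometry.

Step 25
Reactants: 43 [2-(trimethylsilyl)ethoxy]methyl 8-{[(2Z)-4-acetoxy-2-methylbut-2-enoyl]oxy}-15-[(tert-butyldimethylsilyl)oxy]-6-[(triethylsilyl)oxy]elema-1,3,11(13)-trien-12-oate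
Product: 44 (5R,6S,7S,8R,10R)-8-{[(2Z)-4-acetoxy-2-methylbut-2-enoyl]oxy}-6,15-dihydroxyelema-1,3,11(13)-trien-12-oic acid
Conditions: HF (48% aq., 5% v/v), MeCN, 0 °C; then Me3SiOMe
Reagents that add atoms: none
Why: Fluoride removes both silyl ethers and fragments the silylethoxymethyl ester to Me3SiF, ethene and formaldehyde; carboxylic esters and the allylic acetate are stable to dilute HF, and the base-free quench avoids acyl migration.

## Compound list

1 | 3-methylpent-2-en-4-yn-1-ol (E/Z mixture) | C#CC(C)=CCO | starting material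
2 | 3-methylpenta-2,4-dien-1-ol (E/Z mixture) | C=CC(C)=CCO | intermediate
3 | triethyl orthoacetate | CCOC(C)(OCC)OCC | starting material
4 | ethyl 3-ethenyl-3-methylpent-4-enoate | CCOC(=O)CC(C)(C=C)C=C | intermediate
5 | 3-ethenyl-3-methylpent-4-enoic acid | OC(=O)CC(C)(C=C)C=C | intermediate
6 | (4S)-4-benzyl-1,3-oxazolidin-2-one | O=C1N[C@@H](Cc2ccccc2)CO1 | starting material
7 | 3-ethenyl-3-methylpent-4-enoic pivalic anhydride | C=CC(C)(C=C)CC(=O)OC(=O)C(C)(C)C | intermediate
8 | (4S)-4-benzyl-3-(3-ethenyl-3-methylpent-4-enoyl)-1,3-oxazolidin-2-one | C=CC(C)(C=C)CC(=O)N1[C@@H](Cc2ccccc2)COC1=O | intermediate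
9 | tert-butyl bromoacetate | CC(C)(C)OC(=O)CBr | starting material
10 | tert-butyl (3S)-3-{[(4S)-4-benzyl-2-oxo-1,3-oxazolidin-3-yl]carbonyl}-4-ethenyl-4-methylhex-5-enoate | C=CC(C)(C=C)[C@H](CC(=O)OC(C)(C)C)C(=O)N1[C@@H](Cc2ccccc2)COC1=O | intermediate
11 | tert-butyl (3S)-4-ethenyl-3-[(ethylsulfanyl)carbonyl]-4-methylhex-5-enoate | C=CC(C)(C=C)[C@H](CC(=O)OC(C)(C)C)C(=O)SCC | intermediate
12 | tert-butyl (3S)-4-ethenyl-3-formyl-4-methylhex-5-enoate | O=C[C@@H](CC(=O)OC(C)(C)C)C(C)(C=C)C=C | intermediate
13 | but-3-en-1-ol | C=CCCO | starting material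
14 | 1-[(but-3-en-1-yloxy)methyl]-4-methoxybenzene | C=CCCOCc1ccc(OC)cc1 | intermediate
15 | (2Z)-1,4-dichlorobut-2-ene | ClC/C=C\CCl | starting material
16 | 1-{[(5-chloropent-3-en-1-yl)oxy]methyl}-4-methoxybenzene (mainly E) | ClC/C=C/CCOCc1ccc(OC)cc1 | intermediate
17 | {5-[(4-methoxybenzyl)oxy]pent-2-en-1-yl}magnesium chloride | COc1ccc(COCC/C=C/C[Mg]Cl)cc1 | intermediate
18 | cyclopentadienyl{(2E)-5-[(4-methoxybenzyl)oxy]pent-2-en-1-yl}[(S,S)-TADDOLato]titanium | CC1(C)O[C@H]2[C@H](O1)C(c3ccccc3)(c3ccccc3)O[Ti](C/C=C/CCOCc3ccc(OC)cc3)(C3C=CC=C3)OC2(c3ccccc3)c3ccccc3 | intermediate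
19 | tert-butyl (3S)-4-ethenyl-3-[(1R,2R)-1-hydroxy-2-{2-[(4-methoxyphenyl)methoxy]ethyl}but-3-en-1-yl]-4-methylhex-5-enoate | C=C[C@@H](CCOCc1ccc(OC)cc1)[C@@H](O)[C@@H](CC(=O)OC(C)(C)C)C(C)(C=C)C=C | intermediate
20 | (4S,5R)-5-{(3R)-5-[(4-methoxyphenyl)methoxy]pent-1-en-3-yl}-4-(3-methylpenta-1,4-dien-3-yl)dihydrofuran-2(3H)-one | C=C[C@@H](CCOCc1ccc(OC)cc1)[C@H]1OC(=O)C[C@H]1C(C)(C=C)C=C | intermediate
21 | (3aS,4S,7R,7aR)-4-ethenyl-7-{2-[(4-methoxyphenyl)methoxy]ethyl}-4-methyl-3a,4,7,7a-tetrahydro-1-benzofuran-2(3H)-one | C=C[C@@]1(C)C=C[C@@H](CCOCc2ccc(OC)cc2)[C@H]2OC(=O)C[C@@H]12 | intermediate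
22 | C4 dimethylaminomethyl derivative of 21 (C4 epimers) | C=C[C@@]1(C)C=C[C@@H](CCOCc2ccc(OC)cc2)[C@H]2OC(=O)C(CN(C)C)[C@@H]12 | intermediate
23 | C4 trimethylammoniomethyl iodide of 21 (C4 epimers) | C=C[C@@]1(C)C=C[C@@H](CCOCc2ccc(OC)cc2)[C@H]2OC(=O)C(C[N+](C)(C)C)[C@@H]12.[I-] | intermediate
24 | (3aR,4S,7R,7aR)-4-ethenyl-7-{2-[(4-methoxyphenyl)methoxy]ethyl}-4-methyl-3-methylidene-3a,4,7,7a-tetrahydro-1-benzofuran-2(3H)-one | C=C[C@@]1(C)C=C[C@@H](CCOCc2ccc(OC)cc2)[C@H]2OC(=O)C(=C)[C@@H]12 | intermediate
25 | (1R,2R,5S,6R)-5-ethenyl-6-(3-hydroxyprop-1-en-2-yl)-2-{2-[(4-methoxyphenyl)methoxy]ethyl}-5-methylcyclohex-3-en-1-ol | C=C[C@@]1(C)C=C[C@@H](CCOCc2ccc(OC)cc2)[C@@H](O)[C@H]1C(=C)CO | intermediate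
26 | 15-[(tert-butyldimethylsilyl)oxy]-12-[(4-methoxybenzyl)oxy]-13-norelema-1,3,8-trien-6-ol | C=C[C@@]1(C)C=C[C@@H](CCOCc2ccc(OC)cc2)[C@@H](O)[C@H]1C(=C)CO[Si](C)(C)C(C)(C)C | intermediate
27 | 15-[(tert-butyldimethylsilyl)oxy]-12-[(4-methoxybenzyl)oxy]-6-[(triethylsilyl)oxy]-13-norelema-1,3,8-triene | C=C[C@@]1(C)C=C[C@@H](CCOCc2ccc(OC)cc2)[C@@H](O[Si](CC)(CC)CC)[C@H]1C(=C)CO[Si](C)(C)C(C)(C)C | intermediate
28 | 15-[(tert-butyldimethylsilyl)oxy]-6-[(triethylsilyl)oxy]-13-norelema-1,3,8-trien-12-ol | C=C[C@@]1(C)C=C[C@@H](CCO)[C@@H](O[Si](CC)(CC)CC)[C@H]1C(=C)CO[Si](C)(C)C(C)(C)C | intermediate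
29 | 15-[(tert-butyldimethylsilyl)oxy]-6-[(triethylsilyl)oxy]-13-norelema-1,3,8-trien-12-oic acid | C=C[C@@]1(C)C=C[C@@H](CC(=O)O)[C@@H](O[Si](CC)(CC)CC)[C@H]1C(=C)CO[Si](C)(C)C(C)(C)C | intermediate
30 | 15-[(tert-butyldimethylsilyl)oxy]-9-iodo-6-[(triethylsilyl)oxy]-13-norelema-1,3-dien-12,8-olide (O8 cis to C7–C11; iodine trans to O8) | C=C[C@@]1(C)[C@H](I)[C@H]2OC(=O)C[C@H]2[C@@H](O[Si](CC)(CC)CC)[C@H]1C(=C)CO[Si](C)(C)C(C)(C)C | intermediate
31 | 15-[(tert-butyldimethylsilyl)oxy]-6-[(triethylsilyl)oxy]-13-norelema-1,3-dien-12,8-olide | C=C[C@@]1(C)C[C@H]2OC(=O)C[C@H]2[C@@H](O[Si](CC)(CC)CC)[C@H]1C(=C)CO[Si](C)(C)C(C)(C)C | intermediate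
32 | C11 dimethylaminomethyl derivative of 31 (C11 epimers) | C=C[C@@]1(C)C[C@H]2OC(=O)C(CN(C)C)[C@H]2[C@@H](O[Si](CC)(CC)CC)[C@H]1C(=C)CO[Si](C)(C)C(C)(C)C | intermediate
33 | C11 trimethylammoniomethyl iodide of 31 (C11 epimers) | C=C[C@@]1(C)C[C@H]2OC(=O)C(C[N+](C)(C)C)[C@H]2[C@@H](O[Si](CC)(CC)CC)[C@H]1C(=C)CO[Si](C)(C)C(C)(C)C.[I-] | intermediate
34 | 15-[(tert-butyldimethylsilyl)oxy]-6-[(triethylsilyl)oxy]elema-1,3,11(13)-trien-12,8-olide | C=C[C@@]1(C)C[C@H]2OC(=O)C(=C)[C@H]2[C@@H](O[Si](CC)(CC)CC)[C@H]1C(=C)CO[Si](C)(C)C(C)(C)C | intermediate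
35 | lithium 15-[(tert-butyldimethylsilyl)oxy]-8-hydroxy-6-[(triethylsilyl)oxy]elema-1,3,11(13)-trien-12-oate | C=C[C@@]1(C)C[C@@H](O)[C@@H](C(=C)C(=O)[O-])[C@@H](O[Si](CC)(CC)CC)[C@H]1C(=C)CO[Si](C)(C)C(C)(C)C.[Li+] | intermediate
36 | [2-(trimethylsilyl)ethoxy]methyl 15-[(tert-butyldimethylsilyl)oxy]-8-hydroxy-6-[(triethylsilyl)oxy]elema-1,3,11(13)-trien-12-oate | C=C[C@@]1(C)C[C@@H](O)[C@@H](C(=C)C(=O)OCOCC[Si](C)(C)C)[C@@H](O[Si](CC)(CC)CC)[C@H]1C(=C)CO[Si](C)(C)C(C)(C)C | intermediate
37 | 3-methylfuran-2(5H)-one | CC1=CCOC1=O | starting material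
38 | potassium (2Z)-4-hydroxy-2-methylbut-2-enoate | OC/C=C(/C)C(=O)[O-].[K+] | intermediate
39 | 4-methoxybenzyl (2Z)-4-hydroxy-2-methylbut-2-enoate | OC/C=C(/C)C(=O)OCc1ccc(OC)cc1 | intermediate
40 | 4-methoxybenzyl (2Z)-4-(acetyloxy)-2-methylbut-2-enoate | CC(=O)OC/C=C(/C)C(=O)OCc1ccc(OC)cc1 | intermediate
41 | (2Z)-4-(acetyloxy)-2-methylbut-2-enoic acid | CC(=O)OC/C=C(/C)C(=O)O | intermediate
42 | (2Z)-4-(acetyloxy)-2-methylbut-2-enoic 2,4,6-trichlorobenzoic anhydride | CC(=O)OC/C=C(/C)C(=O)OC(=O)c1c(Cl)cc(Cl)cc1Cl | intermediate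
43 | [2-(trimethylsilyl)ethoxy]methyl 8-{[(2Z)-4-acetoxy-2-methylbut-2-enoyl]oxy}-15-[(tert-butyldimethylsilyl)oxy]-6-[(triethylsilyl)oxy]elema-1,3,11(13)-trien-12-oate | C=C[C@@]1(C)C[C@@H](OC(=O)/C(C)=C\COC(C)=O)[C@@H](C(=C)C(=O)OCOCC[Si](C)(C)C)[C@@H](O[Si](CC)(CC)CC)[C@H]1C(=C)CO[Si](C)(C)C(C)(C)C | intermediate
44 | (5R,6S,7S,8R,10R)-8-{[(2Z)-4-acetoxy-2-methylbut-2-enoyl]oxy}-6,15-dihydroxyelema-1,3,11(13)-trien-12-oic acid | C=C[C@@]1(C)C[C@@H](OC(=O)/C(C)=C\COC(C)=O)[C@@H](C(=C)C(=O)O)[C@@H](O)[C@H]1C(=C)CO | target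

## Step count and least certain steps

Total: 25 steps. Longest linear sequence: 21 steps (steps 1–7, 10–21, 24, 25).

Step 12 (key step). The likely failure is poor discrimination between the two diastereotopic C10 vinyl groups, because the spectator methyl and vinyl groups are nearly the same size; the C10 ratio could be low or even reversed. The fallback moves the control from the substrate to the catalyst. It sets out from 19, which is silylated (Et3SiCl, imidazole) to the triethylsilyl ether F1. F1 is closed with one enantiomer of the chiral molybdenum alkylidene Mo(=N-2,6-iPr2C6H3)(=CHCMe2Ph)(3,3′-di-tert-butyl-5,5′,6,6′-tetramethylbiphenyl-2,2′-diolate), the antipode being chosen that selects the required vinyl group, to give cyclohexene F2. Bu4NF then removes the silyl group, and the alkoxide closes onto the tert-butyl ester, which returns the route to 21.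

Step 10. The likely failure is erosion of the facial selectivity: the aldehyde prefers Felkin attack, which is opposite to the face the reagent must deliver, and the tert-alkyl group on C5 may make this bias large. The fallback uses only matched substrate control. It sets out from 16 and 12. Bu3SnLi converts 16 into the allylstannane F3. BF3·OEt2-promoted addition of F3 to 12 goes through an open transition state and gives the syn, Felkin alcohol F4, which has the correct C7 and the wrong C6. Dess–Martin oxidation gives the ketone F5. Reduction with Li[HB(sBu)3] at −78 °C is Felkin-controlled by the C5 centre, delivers hydride to the face that gives 6R, and returns to 19.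

Step 19. The likely failure is rearrangement of the C9 radical by 3-exo closure onto the C10 vinyl group and reopening to the tertiary C10 radical (a 1,2-vinyl shift) before hydrogen transfer. The fallback avoids any C9 radical and sets out from 28. (HMe2Si)2NH gives the dimethylsilyl ether F6. Zerovalent platinum (Pt2[(CH2=CHSiMe2)2O]3, high dilution) closes the oxasilinane F7 by intramolecular syn hydrosilylation of C8=C9, with silicon on C8 cis to the C7 chain. Tamao oxidation (H2O2, KF, KHCO3) gives the 8,12-diol F8 with retention. TEMPO/PhI(OAc)2 then oxidises the primary alcohol through the lactol to the lactone and returns to 31.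

Step 24. The likely failures are Z to E isomerisation of the enoyl group during activation with DMAP, and slow acylation of the hindered, probably axial O8–H, which leaves time for the hydroxy ester to relactonise. The fallback builds the Z alkene on the substrate and sets out from 36. Esterification with 2-[bis(2,2,2-trifluoroethoxy)phosphoryl]propanoic acid (DCC, DMAP) gives the phosphonate F9. Still–Gennari olefination (KN(SiMe3)2, 18-crown-6, THF, −78 °C) with 2-oxoethyl acetate gives the Z enoate and returns to 43.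

Step 25. The likely failure is acid-promoted closure of the freed C12 acid onto the cis O6–H to give the 6,12-lactone, or acyl migration from O8 to O6, while HF is present. The fallback frees the acid last under neutral conditions and sets out from 35. Alkylation with 2-nitrobenzyl bromide gives the 2-nitrobenzyl ester F10. Acylation with 42 as in step 24 gives F11. HF·pyridine in THF/pyridine removes the silyl ethers while C12 is still an ester, giving the diol F12. Irradiation at 365 nm then cleaves the ester and returns to 44.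

## Further compounds

F1 | step 12 | tert-butyl (3S)-4-ethenyl-3-[(1R,2R)-2-{2-[(4-methoxyphenyl)methoxy]ethyl}-1-[(triethylsilyl)oxy]but-3-en-1-yl]-4-methylhex-5-enoate | C=C[C@@H](CCOCc1ccc(OC)cc1)[C@@H](O[Si](CC)(CC)CC)[C@@H](CC(=O)OC(C)(C)C)C(C)(C=C)C=C
F2 | step 12 | tert-butyl 12-[(4-methoxybenzyl)oxy]-6-[(triethylsilyl)oxy]-3,13-dinorelema-1,8-dien-15-oate | C=C[C@@]1(C)C=C[C@@H](CCOCc2ccc(OC)cc2)[C@@H](O[Si](CC)(CC)CC)[C@H]1CC(=O)OC(C)(C)C
F3 | step 10 | tributyl{5-[(4-methoxybenzyl)oxy]pent-2-en-1-yl}stannane | CCCC[Sn](CCCC)(CCCC)CC=CCCOCc1ccc(OC)cc1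
F4 | step 10 | tert-butyl (3S)-4-ethenyl-3-[(1S,2R)-1-hydroxy-2-{2-[(4-methoxyphenyl)methoxy]ethyl}but-3-en-1-yl]-4-methylhex-5-enoate | C=C[C@@H](CCOCc1ccc(OC)cc1)[C@H](O)[C@@H](CC(=O)OC(C)(C)C)C(C)(C=C)C=C
F5 | step 10 | tert-butyl (3S)-4-ethenyl-3-[(2R)-2-{2-[(4-methoxyphenyl)methoxy]ethyl}but-3-enoyl]-4-methylhex-5-enoate | C=C[C@@H](CCOCc1ccc(OC)cc1)C(=O)[C@@H](CC(=O)OC(C)(C)C)C(C)(C=C)C=C
F6 | step 19 | 12-O-dimethylsilyl ether of 28 | C=C[C@@]1(C)C=C[C@@H](CCO[SiH](C)C)[C@@H](O[Si](CC)(CC)CC)[C@H]1C(=C)CO[Si](C)(C)C(C)(C)C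
F7 | step 19 | 8,12-(dimethylsilanediyl) oxasilinane from F6 (silicon on C8 cis to C7–C11) | C=C[C@@]1(C)C[C@@H]2[C@@H](CCO[Si]2(C)C)[C@@H](O[Si](CC)(CC)CC)[C@H]1C(=C)CO[Si](C)(C)C(C)(C)C
F8 | step 19 | 15-[(tert-butyldimethylsilyl)oxy]-6-[(triethylsilyl)oxy]-13-norelema-1,3-diene-8,12-diol | C=C[C@@]1(C)C[C@@H](O)[C@@H](CCO)[C@@H](O[Si](CC)(CC)CC)[C@H]1C(=C)CO[Si](C)(C)C(C)(C)C
F9 | step 24 | 8-O-{2-[bis(2,2,2-trifluoroethoxy)phosphoryl]propanoyl} derivative of 36 | C=C[C@@]1(C)C[C@@H](OC(=O)C(C)P(=O)(OCC(F)(F)F)OCC(F)(F)F)[C@@H](C(=C)C(=O)OCOCC[Si](C)(C)C)[C@@H](O[Si](CC)(CC)CC)[C@H]1C(=C)CO[Si](C)(C)C(C)(C)C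
F10 | step 25 | 2-nitrobenzyl 15-[(tert-butyldimethylsilyl)oxy]-8-hydroxy-6-[(triethylsilyl)oxy]elema-1,3,11(13)-trien-12-oate | C=C[C@@]1(C)C[C@@H](O)[C@@H](C(=C)C(=O)OCc2ccccc2[N+](=O)[O-])[C@@H](O[Si](CC)(CC)CC)[C@H]1C(=C)CO[Si](C)(C)C(C)(C)C
F11 | step 25 | 2-nitrobenzyl 8-{[(2Z)-4-acetoxy-2-methylbut-2-enoyl]oxy}-15-[(tert-butyldimethylsilyl)oxy]-6-[(triethylsilyl)oxy]elema-1,3,11(13)-trien-12-oate | C=C[C@@]1(C)C[C@@H](OC(=O)/C(C)=C\COC(C)=O)[C@@H](C(=C)C(=O)OCc2ccccc2[N+](=O)[O-])[C@@H](O[Si](CC)(CC)CC)[C@H]1C(=C)CO[Si](C)(C)C(C)(C)C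
F12 | step 25 | 2-nitrobenzyl 8-{[(2Z)-4-acetoxy-2-methylbut-2-enoyl]oxy}-6,15-dihydroxyelema-1,3,11(13)-trien-12-oate | C=C[C@@]1(C)C[C@@H](OC(=O)/C(C)=C\COC(C)=O)[C@@H](C(=C)C(=O)OCc2ccccc2[N+](=O)[O-])[C@@H](O)[C@H]1C(=C)CO
A1 | alternative 1 | 2-(trimethylsilyl)ethyl 3-hydroxy-4-methoxy-5-methylbenzoate | COc1c(O)cc(C(=O)OCC[Si](C)(C)C)cc1C
A2 | alternative 1 | 2-methoxy-2,3-dihydrofuran | COC1CC=CO1
A3 | alternative 1 | endo bicyclo[2.2.2]oct-5-en-2-one adduct fused to a 2-methoxytetrahydrofuran (racemic; one enantiomer shown) | C[Si](C)(C)CCOC(=O)C2=C[C@@]1(C)C(OC)(OC)C(=O)[C@@H]2[C@@H](O[C@H](OC)C3)[C@H]13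
A4 | alternative 2 | 2-bromoprop-2-en-1-yl 3,5-dimethoxy-1-methylcyclohexa-2,5-diene-1-carboxylate | C=C(Br)COC(=O)C1(C)C=C(OC)CC(OC)=C1
A5 | alternative 2 | cis-fused methylene δ-lactone on the 6,8-dimethoxycyclohexadiene | O=C3[C@@]1(C)C=C(OC)C=C(OC)[C@H]1C(=C)CO3
A6 | alternative 3 | methyl 4-[(tert-butyldimethylsilyl)oxy]-3-{[(tert-butyldimethylsilyl)oxy]methylidene}pent-4-enoate | C=C(O[Si](C)(C)C(C)(C)C)C(CC(=O)OC)=CO[Si](C)(C)C(C)(C)C
A7 | alternative 3 | (5S)-5-[(1S,2R,5S)-menthyloxy]-4-methylfuran-2(5H)-one | CC1=CC(=O)O[C@@H]1O[C@H]2C[C@@H](C)CC[C@@H]2C(C)C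
A8 | alternative 3 | endo cycloadduct: cis-fused menthyloxy lactone with C8 silyl enol ether and C6 silyl ether | O=C2O[C@H](O[C@H]3C[C@@H](C)CC[C@@H]3C(C)C)[C@@]1(C)CC(O[Si](C)(C)C(C)(C)C)=C(CC(=O)OC)[C@@H](O[Si](C)(C)C(C)(C)C)[C@H]12
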